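**Retrosynthetic overview** (chain numbered C1 = furyl CH2 to C15 = lactone C=O; target is 6S,11R,12S with both alkenes E)
1. C6–OAc ester C–O bond, formed last: diastereoconvergent (dynamic kinetic) O-acetylation of the C6-epimeric carbinol 20 sets C6 (S).
2. C5–C6: stereo-random, α-selective allylbarium addition of the furan fragment 18 to enal 12.
3. Lactone C12–O bond: Shi epoxide 8 is opened with inversion by the ester carbonyl (5-exo), setting C11 (R) and C12 (S).
4. Chains: Johnson–Claisen on a geranyl acetate-derived allylic alcohol (C11=C12, C13–C15); Cu-catalysed SN2′ opening of isoprene monoxide by a furylmethyl Grignard (C3=C4).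
5. Ring order: the furan is bought intact; the γ-lactone is the only ring built (step 4), before fragment union.

Assumption: the D-fructose-derived Shi ketone, (η5-C5Ph5)Ru(CO)2Cl and both enantiomers of the planar-chiral DMAP complex Fe(η5-C5Ph5)(η5-C10H11N2) are taken as available catalysts.

**Route**

Step 1
Reactants: 1 geranyl acetate
Product: 2 (2E)-5-(3,3-dimethyloxiran-2-yl)-3-methylpent-2-en-1-yl acetate (racemic)
Conditions: mCPBA (1.0 equiv), CH2Cl2, −20 → 0 °C
Reagents that add atoms: 3-chloroperbenzoic acid OOC(=O)c1cccc(Cl)c1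
Why: Prilezhaev epoxidation takes the electron-rich 6,7-alkene; the 2,3-alkene is deactivated by the allylic acetate, and the racemic centre is destroyed in step 3.

Step 2
Reactants: 2 (2E)-5-(3,3-dimethyloxiran-2-yl)-3-methylpent-2-en-1-yl acetate
Product: 4 (2E)-6-hydroxy-3,7-dimethylocta-2,7-dien-1-yl acetate (racemic), via silyl ether 3 (not isolated)
Conditions: TMSOTf (1.2 equiv), DBU (1.5 equiv), toluene, −78 °C → rt; then 1 M HCl, THF, 0 °C
Reagents that add atoms: none
Why: Silyl triflate-mediated epoxide-to-allylic-alcohol isomerisation opens the epoxide at the tertiary carbon and DBU removes a methyl proton, giving the isopropenyl carbinol without touching the acetate.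

Step 3
Reactants: 4 (2E)-6-hydroxy-3,7-dimethylocta-2,7-dien-1-yl acetate; 5 triethyl orthoacetate
Product: 7 ethyl (4E,8E)-10-(acetyloxy)-4,8-dimethyldeca-4,8-dienoate, via ketene acetal 6 (not isolated)
Conditions: MeC(OEt)3 (5 equiv), EtCO2H (5 mol %), 138 °C, EtOH distilled off
Reagents that add atoms: none
Why: Johnson–Claisen rearrangement through a chair transition state with the chain equatorial gives the E-trisubstituted alkene (typically ≥95:5) and adds C14–C15 under acetate-compatible, base-free conditions.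

Step 4
Reactants: 7 ethyl (4E,8E)-10-(acetyloxy)-4,8-dimethyldeca-4,8-dienoate
Product: 9 (2E,6R)-6-hydroxy-3-methyl-6-[(2S)-2-methyl-5-oxooxolan-2-yl]hex-2-en-1-yl acetate, via epoxy ester 8 (not isolated)
Conditions: D-fructose-derived Shi ketone (30 mol %), KHSO5 (as 2KHSO5·KHSO4·K2SO4, 1.4 equiv), K2CO3, Bu4NHSO4 (cat.), MeCN/DMM/aq Na2B4O7–Na2EDTA (pH 10.5), 0 °C; extract; then CSA (10 mol %), wet CH2Cl2, 0 °C → rt
Reagents that add atoms: potassium peroxymonosulfate [K+].[O-]S(=O)(=O)OO; water O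
Why: Shi epoxidation (spiro dioxirane transition state) gives the (2R,3R)-epoxide at the only electron-rich alkene; the ester carbonyl then opens it 5-exo at the tertiary carbon with inversion, so C12 becomes S and C11 keeps the epoxide oxygen as R.

Step 5
Reactants: 9 (2E,6R)-6-hydroxy-3-methyl-6-[(2S)-2-methyl-5-oxooxolan-2-yl]hex-2-en-1-yl acetate
Product: 10 (5S)-5-[(1R,4E)-1,6-dihydroxy-4-methylhex-4-en-1-yl]-5-methyloxolan-2-one
Conditions: K2CO3 (0.3 equiv), MeOH, 0 °C, 1 h; AcOH quench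
Reagents that add atoms: none
Why: Zemplén-type transesterification removes the unhindered primary allylic acetate quickly; any ring-opened hydroxy ester closes back to the favoured γ-lactone on acidic work-up.

Step 6
Reactants: 10 (5S)-5-[(1R,4E)-1,6-dihydroxy-4-methylhex-4-en-1-yl]-5-methyloxolan-2-one
Product: 12 (1R,4E)-4-methyl-1-[(2S)-2-methyl-5-oxooxolan-2-yl]-6-oxohex-4-en-1-yl acetate, via hydroxy enal 11 (not isolated)
Conditions: MnO2 (15 equiv), CH2Cl2, rt; filter; then Ac2O (3 equiv), pyridine, DMAP (5 mol %), 0 °C → rt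
Reagents that add atoms: acetic anhydride CC(=O)OC(C)=O
Why: MnO2 oxidises only the allylic primary alcohol, and acetylating C11–OH now removes the only other carbinol that a hydrogen-transfer catalyst could epimerise in step 11.

Step 7
Reactants: 13 furan-3-ylmethanol
Product: 14 3-(chloromethyl)furan
Conditions: SOCl2 (1.1 equiv), pyridine (1.1 equiv), Et2O, 0 °C; used as an ethereal solution
Reagents that add atoms: thionyl chloride O=S(Cl)Cl
Why: Standard chlorodehydroxylation of a primary furylmethyl alcohol, buffered with pyridine to protect the furan.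

Step 8
Reactants: 14 3-(chloromethyl)furan; 15 2-methyl-2-vinyloxirane (racemic)
Product: 17 (2E)-5-(furan-3-yl)-2-methylpent-2-en-1-ol, via Grignard reagent 16 (not isolated)
Conditions: Mg, THF, 0 °C (slow addition); then 15 (1.2 equiv), CuI (10 mol %), THF, −30 → 0 °C; aq NH4Cl
Reagents that add atoms: none
Why: Cu-catalysed anti-SN2′ opening of the vinyl epoxide through its s-trans conformer gives the E-trisubstituted allylic alcohol (typically about 9:1, minor Z removed by chromatography), forming C1–C2 and C3=C4 in one step.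

Step 9
Reactants: 17 (2E)-5-(furan-3-yl)-2-methylpent-2-en-1-ol
Product: 18 3-[(3E)-5-chloro-4-methylpent-3-en-1-yl]furan
Conditions: PPh3 (1.3 equiv), CCl4, reflux, 1 h
Reagents that add atoms: tetrachloromethane ClC(Cl)(Cl)Cl
Why: Appel chlorination converts primary allylic alcohols to chlorides under neutral conditions without allylic transposition or E/Z loss.

Step 10
Reactants: 18 3-[(3E)-5-chloro-4-methylpent-3-en-1-yl]furan; 12 (1R,4E)-4-methyl-1-[(2S)-2-methyl-5-oxooxolan-2-yl]-6-oxohex-4-en-1-yl acetate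
Product: 20 (1R,4E,8E)-11-(furan-3-yl)-6-hydroxy-4,8-dimethyl-1-[(2S)-2-methyl-5-oxooxolan-2-yl]undeca-4,8-dien-1-yl acetate (about 1:1 C6 epimers), via allylbarium chloride 19 (not isolated)
Conditions: Li, biphenyl, THF, rt; BaI2 (anhydrous), rt; cool to −78 °C, add 18 (1.2 equiv), 20 min; add 12 (1.0 equiv), −78 °C, 30 min; aq NH4Cl
Reagents that add atoms: none
Why: Allylbarium reagents add 1,2 to aldehydes at the α-carbon with retention of alkene geometry, and at −78 °C the aldehyde reacts far faster than the acetate or lactone; C6 is deliberately left uncontrolled and is set in step 11.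

Step 11
Reactants: 20 (1R,4E,8E)-11-(furan-3-yl)-6-hydroxy-4,8-dimethyl-1-[(2S)-2-methyl-5-oxooxolan-2-yl]undeca-4,8-dien-1-yl acetate (C6 epimers)
Product: 21 Irciformonin F, (1R,4E,6S,8E)-11-(furan-3-yl)-4,8-dimethyl-1-[(2S)-2-methyl-5-oxooxolan-2-yl]undeca-4,8-diene-1,6-diyl diacetate
Conditions: (η5-C5Ph5)Ru(CO)2Cl (5 mol %), KOt-Bu (5 mol %), Fe(η5-C5Ph5)(η5-C10H11N2) planar-chiral DMAP (2 mol %, the enantiomer that acylates the (S)-carbinol, i.e. the antipode of the one giving (R)-1-phenylethyl acetate), acetyl isopropyl carbonate (1.5 equiv), toluene/tert-amyl alcohol 1:1, 10 °C → rt, 48 h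
Reagents that add atoms: acetyl isopropyl carbonate CC(C)OC(=O)OC(C)=O
Why: Proposed new method: a non-enzymatic dynamic kinetic acetylation of a polyunsaturated alkenyl/allyl-methyl carbinol, in which the Ru alkoxide epimerises C6 by reversible β-hydride elimination and re-addition through a Ru-bound β,β-disubstituted enone (hindered towards 1,4-hydride transfer, and C6–OH is the only free carbinol), while the chiral acylpyridinium distinguishes the alkenyl π-arm bearing a cis-β-methyl from the CH2 arm and acetylates only the (S)-epimer, so both epimers converge on the (6S)-acetate, which the Ru catalyst cannot racemise; the closest known reaction types are the Ru/planar-chiral-DMAP dynamic kinetic resolution of aryl alkyl carbinols, the kinetic resolution of simple allylic alcohols with the same iron catalyst, and the Ru/lipase dynamic kinetic resolution of small allylic alcohols.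

**Compound list**
1 | geranyl acetate, (2E)-3,7-dimethylocta-2,6-dien-1-yl acetate | CC(C)=CCC/C(C)=C/COC(C)=O | starting material
2 | (2E)-5-(3,3-dimethyloxiran-2-yl)-3-methylpent-2-en-1-yl acetate (racemic) | CC(=O)OC/C=C(\C)CCC1OC1(C)C | intermediate
3 | (2E)-3,7-dimethyl-6-[(trimethylsilyl)oxy]octa-2,7-dien-1-yl acetate (racemic silyl ether) | CC(=O)OC/C=C(\C)CCC(O[Si](C)(C)C)C(C)=C | intermediate
4 | (2E)-6-hydroxy-3,7-dimethylocta-2,7-dien-1-yl acetate (racemic) | CC(=O)OC/C=C(\C)CCC(O)C(C)=C | intermediate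
5 | triethyl orthoacetate (1,1,1-triethoxyethane) | CCOC(C)(OCC)OCC | starting material
6 | (2E)-6-[(1-ethoxyethenyl)oxy]-3,7-dimethylocta-2,7-dien-1-yl acetate (ketene acetal, racemic) | C=C(OCC)OC(CC/C(C)=C/COC(C)=O)C(C)=C | intermediate
7 | ethyl (4E,8E)-10-(acetyloxy)-4,8-dimethyldeca-4,8-dienoate | CCOC(=O)CC/C(C)=C/CC/C(C)=C/COC(C)=O | intermediate
8 | ethyl 3-[(2R,3R)-3-[(3E)-5-(acetyloxy)-3-methylpent-3-en-1-yl]-2-methyloxiran-2-yl]propanoate (epoxy ester) | CCOC(=O)CC[C@@]1(C)O[C@@H]1CC/C(C)=C/COC(C)=O | intermediate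
9 | (2E,6R)-6-hydroxy-3-methyl-6-[(2S)-2-methyl-5-oxooxolan-2-yl]hex-2-en-1-yl acetate | CC(=O)OC/C=C(\C)CC[C@@H](O)[C@]1(C)CCC(=O)O1 | intermediate
10 | (5S)-5-[(1R,4E)-1,6-dihydroxy-4-methylhex-4-en-1-yl]-5-methyloxolan-2-one | OC/C=C(\C)CC[C@@H](O)[C@]1(C)CCC(=O)O1 | intermediate
11 | (2E,6R)-6-hydroxy-3-methyl-6-[(2S)-2-methyl-5-oxooxolan-2-yl]hex-2-enal (hydroxy enal) | O=C/C=C(\C)CC[C@@H](O)[C@]1(C)CCC(=O)O1 | intermediate
12 | (1R,4E)-4-methyl-1-[(2S)-2-methyl-5-oxooxolan-2-yl]-6-oxohex-4-en-1-yl acetate | O=C/C=C(\C)CC[C@@H](OC(C)=O)[C@]1(C)CCC(=O)O1 | intermediate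
13 | furan-3-ylmethanol | OCc1ccoc1 | starting material
14 | 3-(chloromethyl)furan | ClCc1ccoc1 | intermediate
15 | 2-methyl-2-vinyloxirane (isoprene monoxide, racemic) | C=CC1(C)CO1 | starting material
16 | (furan-3-ylmethyl)magnesium chloride | Cl[Mg]Cc1ccoc1 | intermediate
17 | (2E)-5-(furan-3-yl)-2-methylpent-2-en-1-ol | OC/C(C)=C/CCc1ccoc1 | intermediate
18 | 3-[(3E)-5-chloro-4-methylpent-3-en-1-yl]furan | ClC/C(C)=C/CCc1ccoc1 | intermediate
19 | [(2E)-5-(furan-3-yl)-2-methylpent-2-en-1-yl]barium chloride | Cl[Ba]C/C(C)=C/CCc1ccoc1 | intermediate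
20 | (1R,4E,8E)-11-(furan-3-yl)-6-hydroxy-4,8-dimethyl-1-[(2S)-2-methyl-5-oxooxolan-2-yl]undeca-4,8-dien-1-yl acetate (C6 epimers) | OC(/C=C(\C)CC[C@@H](OC(C)=O)[C@]1(C)CCC(=O)O1)C/C(C)=C/CCc1ccoc1 | intermediate
21 | Irciformonin F, (1R,4E,6S,8E)-11-(furan-3-yl)-4,8-dimethyl-1-[(2S)-2-methyl-5-oxooxolan-2-yl]undeca-4,8-diene-1,6-diyl diacetate | CC(=O)O[C@H](/C=C(\C)CC[C@@H](OC(C)=O)[C@]1(C)CCC(=O)O1)C/C(C)=C/CCc1ccoc1 | target

**Step count**
Total steps: 11. Longest linear sequence: 8 (steps 1–6, 10, 11 from geranyl acetate).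

**Three steps most likely to fail, with fallbacks**

Step 11 (the proposed new step): racemisation may be slow, or the acyl-transfer catalyst may discriminate poorly on this substrate. The fallback uses known chemistry, sets out from 20 and comes back at 21. Dess–Martin oxidation (NaHCO3, CH2Cl2) converts both epimers into the single enone (1R,4E,8E)-11-(furan-3-yl)-4,8-dimethyl-1-[(2S)-2-methyl-5-oxooxolan-2-yl]-6-oxoundeca-4,8-dien-1-yl acetate F1. Corey–Bakshi–Shibata reduction ((R)-2-methyl-CBS-oxazaborolidine, catecholborane, toluene, −78 °C, alkenyl arm as the large group) gives (1R,4E,6S,8E)-11-(furan-3-yl)-6-hydroxy-4,8-dimethyl-1-[(2S)-2-methyl-5-oxooxolan-2-yl]undeca-4,8-dien-1-yl acetate F2. Ac2O/pyridine/DMAP then gives 21.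

Step 10: the allylbarium reagent may attack the esters or give γ-adduct. The fallback builds C3=C4 from an alkyne instead of an allyl metal; it sets out from 12 and comes back at 20. Zn-mediated Barbier propargylation (propargyl bromide, Zn, THF/aq NH4Cl, 0 °C) gives (1R,4E)-6-hydroxy-4-methyl-1-[(2S)-2-methyl-5-oxooxolan-2-yl]non-4-en-8-yn-1-yl acetate F3. Zr-catalysed methylalumination (Me3Al, Cp2ZrCl2, 1 equiv H2O, CH2Cl2, −20 °C) with I2 quench gives (1R,4E,8E)-6-hydroxy-9-iodo-4,8-dimethyl-1-[(2S)-2-methyl-5-oxooxolan-2-yl]nona-4,8-dien-1-yl acetate F4. Separately, Wittig methylenation of furan-3-carbaldehyde (Ph3P=CH2, THF) gives 3-ethenylfuran F5, and 9-BBN hydroboration of it gives 9-[2-(furan-3-yl)ethyl]-9-borabicyclo[3.3.1]nonane F6. B-alkyl Suzuki–Miyaura coupling of F4 and F6 (PdCl2(dppf), K3PO4, DMF/THF/H2O, rt) returns 20.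

Step 2: the Lewis acid may trigger ketone formation or cyclisation instead of clean isomerisation. The fallback sets out from 1 (bypassing 2 and 3) and comes back at 4. Schenck ene photooxygenation of 1 (O2, tetraphenylporphyrin, hν, CH2Cl2, 0 °C) gives (2E)-6-hydroperoxy-3,7-dimethylocta-2,7-dien-1-yl acetate F7 together with its tertiary regioisomer. PPh3 reduction in the same pot and chromatography deliver 4, at the cost of roughly half the material.

**Further compounds**
F1 | step 11 | (1R,4E,8E)-11-(furan-3-yl)-4,8-dimethyl-1-[(2S)-2-methyl-5-oxooxolan-2-yl]-6-oxoundeca-4,8-dien-1-yl acetate | O=C(/C=C(\C)CC[C@@H](OC(C)=O)[C@]1(C)CCC(=O)O1)C/C(C)=C/CCc1ccoc1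
F2 | step 11 | (1R,4E,6S,8E)-11-(furan-3-yl)-6-hydroxy-4,8-dimethyl-1-[(2S)-2-methyl-5-oxooxolan-2-yl]undeca-4,8-dien-1-yl acetate | O[C@H](/C=C(\C)CC[C@@H](OC(C)=O)[C@]1(C)CCC(=O)O1)C/C(C)=C/CCc1ccoc1
F3 | step 10 | (1R,4E)-6-hydroxy-4-methyl-1-[(2S)-2-methyl-5-oxooxolan-2-yl]non-4-en-8-yn-1-yl acetate (C6 epimers) | C#CCC(O)/C=C(\C)CC[C@@H](OC(C)=O)[C@]1(C)CCC(=O)O1
F4 | step 10 | (1R,4E,8E)-6-hydroxy-9-iodo-4,8-dimethyl-1-[(2S)-2-methyl-5-oxooxolan-2-yl]nona-4,8-dien-1-yl acetate (C6 epimers) | I/C=C(C)/CC(O)/C=C(\C)CC[C@@H](OC(C)=O)[C@]1(C)CCC(=O)O1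
F5 | step 10 | 3-ethenylfuran | C=Cc1ccoc1
F6 | step 10 | 9-[2-(furan-3-yl)ethyl]-9-borabicyclo[3.3.1]nonane | C(Cc1ccoc1)B1C2CCCC1CCC2
F7 | step 2 | (2E)-6-hydroperoxy-3,7-dimethylocta-2,7-dien-1-yl acetate (racemic) | CC(=O)OC/C=C(\C)CCC(OO)C(C)=C
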